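**Retrosynthetic overview**

1. Feature: in ring B the ether oxygen on C9 and the acetoxy oxygen on C6 are 1,4-related through C8 and C7 (O–C9–C8–C7–C6–O). This is the γ-hydroxy ketone pattern formed when a C9 ketyl is joined to the β-carbon C8 of a C6 enone, so ring B is opened at C8–C9 and reclosed by SmI2 (17 → 18).
2. Seco keto-enone 17 comes from the trans-fused γ-lactone 14 (C9 carbonyl, C6 oxygen) and the alkyllithium made from iodide 5. Lactone 14 comes from (+)-sclareolide 6 by excision of C11/C12 (Kochi decarboxylation, ozonolysis), C8–C9 ketol cleavage and a Wharton 1,3-transposition.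
3. After ring B: C6 reduction and acetylation; ring C by 5-exo opening of a reagent-set (13R)-13,16-epoxide by the 9α-hydroxyl (inversion gives 13S); ring D by oxidative lactonisation of the 15,16-diol.
4. Ring order: A (from sclareolide), B (key step), C, D.

Key step: step 13

Assumption 1: labdane numbering is used throughout, seco compounds included; all decalins have 5α-H and 10β-methyl; the epoxide configuration of 12 and the C6 configuration of 13, 14 and 16 are inconsequential and are carried as mixtures.
Assumption 2: in step 17 the ligand enantiomer used is the one that delivers the (13R)-epoxide.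

**Route**

Step 1
Reactants: 1 3-methylbut-3-en-1-ol (isoprenol)
Product: 3 3-methylidenepentane-1,5-diol, via dilithio isoprenol 2 (not isolated)
Conditions: n-BuLi (2.2 equiv), TMEDA, Et2O/hexane, 0 °C to rt; paraformaldehyde, −78 °C to rt; H2O
Reagents that add atoms: formaldehyde (from paraformaldehyde), C=O
Why: Alkoxide-assisted allylic lithiation of the methyl group gives a symmetric 2-substituted allyl anion that is hydroxymethylated by formaldehyde (dianion alkylation), so either terminus gives the same diol.

Step 2
Reactants: 3 3-methylidenepentane-1,5-diol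
Product: 4 5-[(tert-butyldimethylsilyl)oxy]-3-methylidenepentan-1-ol
Conditions: 3 (3 equiv), TBSCl (1 equiv), imidazole, DMF, 0 °C; excess 3 recovered
Reagents that add atoms: tert-butyldimethylsilyl chloride, CC(C)(C)[Si](C)(C)Cl
Why: Silyl ether formation on a symmetric primary diol used in excess should give mainly the mono-ether.

Step 3
Reactants: 4 5-[(tert-butyldimethylsilyl)oxy]-3-methylidenepentan-1-ol
Product: 5 tert-butyl[(5-iodo-3-methylidenepentyl)oxy]dimethylsilane
Conditions: I2, PPh3, imidazole, CH2Cl2, 0 °C
Reagents that add atoms: iodine, II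
Why: Appel-type iodination of the primary alcohol by SN2 displacement of the oxyphosphonium group; the alkene and silyl ether are inert.

Step 4
Reactants: 6 (+)-sclareolide
Product: 7 8α-hydroxy-11-homodriman-12-oic acid
Conditions: KOH, MeOH/H2O, reflux; 1 M HCl to pH 4 at 0 °C, extraction without heating
Reagents that add atoms: potassium hydroxide, [K+].[OH-]
Why: Saponification of the γ-lactone, with a cold, weakly acidic work-up so that the free 8α-hydroxy acid is collected before it relactonises.

Step 5
Reactants: 7 8α-hydroxy-11-homodriman-12-oic acid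
Product: 8 drim-9(11)-en-8α-ol
Conditions: Pb(OAc)4 (1.2 equiv), Cu(OAc)2 (0.3 equiv), pyridine, benzene, 80 °C
Reagents that add atoms: none
Why: Kochi oxidative decarboxylation, in which tetravalent lead gives the C11 primary radical and divalent copper oxidises it with loss of the only β-hydrogen (H-9), so the exocyclic 9(11)-alkene is the only possible olefin.

Step 6
Reactants: 8 drim-9(11)-en-8α-ol
Product: 9 8α-hydroxy-11-nordriman-9-one
Conditions: O3, CH2Cl2/MeOH, −78 °C; Me2S, −78 °C to rt
Reagents that add atoms: ozone, O=[O+][O-]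
Why: Ozonolysis of the 1,1-disubstituted alkene removes C11 as formaldehyde and leaves the C9 ketone, the tertiary alcohol being inert.

Step 7
Reactants: 9 8α-hydroxy-11-nordriman-9-one
Product: 10 (1S,2S)-1,3,3-trimethyl-2-(3-oxobutyl)cyclohexane-1-carboxylic acid
Conditions: Pb(OAc)4 (1.2 equiv), AcOH/H2O 9:1, rt
Reagents that add atoms: water, O
Why: Criegee-type cleavage of the α-ketol through the lead alkoxide of the tertiary 8-hydroxyl breaks C8–C9 and gives the C8 methyl ketone and, after hydrolysis of the acyl acetate, the C9 acid, with C5 and C10 untouched.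

Step 8
Reactants: 10 (1S,2S)-1,3,3-trimethyl-2-(3-oxobutyl)cyclohexane-1-carboxylic acid
Product: 11 (1S,2S)-1,3,3-trimethyl-2-[(1E)-3-oxobut-1-en-1-yl]cyclohexane-1-carboxylic acid
Conditions: IBX (3 equiv), DMSO/fluorobenzene, 75 °C
Reagents that add atoms: none
Why: IBX-mediated α,β-dehydrogenation of the ketone through its enol, where only the C7–C6 side carries a β-hydrogen, so the (E)-3-oxobutenyl chain is the only possible enone.

Step 9
Reactants: 11 (1S,2S)-1,3,3-trimethyl-2-[(1E)-3-oxobut-1-en-1-yl]cyclohexane-1-carboxylic acid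
Product: 12 (1S,2S)-2-(3-acetyloxiran-2-yl)-1,3,3-trimethylcyclohexane-1-carboxylic acid (trans-epoxide, both diastereomers)
Conditions: 30% H2O2, NaOH (1.5 equiv), MeOH, 0 °C; 1 M HCl to pH 4, 0 °C
Reagents that add atoms: hydrogen peroxide, OO
Why: Weitz–Scheffer nucleophilic epoxidation of the (E)-enone gives the trans-epoxide, whose two diastereomers need no separation because C6 later becomes a ketone and C7 an sp2 carbon.

Step 10
Reactants: 12 (1S,2S)-2-(3-acetyloxiran-2-yl)-1,3,3-trimethylcyclohexane-1-carboxylic acid
Product: 14 (3aS,7aS)-4,4,7a-trimethyl-3-[(1E)-prop-1-en-1-yl]hexahydro-2-benzofuran-1(3H)-one (trans-fused 9,6-lactone, C6 epimers), via allylic hydroxy acid 13 (not isolated)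
Conditions: N2H4·H2O (4 equiv), AcOH (cat.), MeOH, 0 °C to rt; aqueous work-up; EDC·HCl, DMAP (cat.), CH2Cl2, rt
Reagents that add atoms: none
Why: Wharton transposition (hydrazone, epoxide opening to the vinyl diazene, loss of N2) moves the oxygen from C8 to C6 and forms the (E)-propenyl group, after which Steglich-type carbodiimide lactonisation ties the C6 hydroxyl to the C9 acid.

Step 11
Reactants: 5 tert-butyl[(5-iodo-3-methylidenepentyl)oxy]dimethylsilane; 14 trans-fused 9,6-lactone
Product: 16 1-[(1S,2S)-2-[(2E)-1-hydroxybut-2-en-1-yl]-1,3,3-trimethylcyclohexyl]-6-[(tert-butyldimethylsilyl)oxy]-4-methylidenehexan-1-one (C6 epimers, in equilibrium with its cyclic hemiketal), via alkyllithium 15 (not isolated)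
Conditions: 5, t-BuLi (2.05 equiv), Et2O/pentane, −78 °C; 14 in THF, −78 to −40 °C; sat. aq. NH4Cl
Reagents that add atoms: none
Why: Iodine–lithium exchange followed by single addition of the primary alkyllithium to the hindered, non-enolisable lactone carbonyl, the lithium hemiketal alkoxide surviving at low temperature so that no second addition occurs.

Step 12
Reactants: 16 seco hydroxy ketone
Product: 17 (2E)-1-[(1S,2S)-2-{6-[(tert-butyldimethylsilyl)oxy]-4-methylidenehexanoyl}-2,6,6-trimethylcyclohexyl]but-2-en-1-one (8,9-seco keto-enone)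
Conditions: Dess–Martin periodinane (1.5 equiv), pyridine, CH2Cl2, 0 °C to rt
Reagents that add atoms: none
Why: Dess–Martin oxidation of the allylic alcohol (open form of the hemiketal) gives the (E)-enone under non-basic conditions, so C5, now α to a ketone, should keep its configuration.

Step 13
Reactants: 17 8,9-seco keto-enone
Product: 18 15-[(tert-butyldimethylsilyl)oxy]-9α-hydroxylabd-13(16)-en-6-one (8α-methyl)
Conditions: SmI2 (2.5 equiv, 0.1 M in THF), HMPA (10 equiv), THF, −78 °C, slow addition of 17, then −40 °C; sat. aq. NH4Cl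
Reagents that add atoms: none
Why: Single-electron transfer from divalent samarium to the enone (and, with HMPA, to the C9 ketone) gives a radical anion, C9 and the enone β-carbon C8 are joined, and a second electron leaves the samarium enolate of the C6 ketone (C6=C7) and the C9 alkoxide, both protonated only on quench. The closest known reaction type is the SmI2 ketone–enone (ketyl–olefin) reductive cyclisation, here in the less usual mode in which the acceptor carbonyl lies inside the new ring. Ring B closes 6-endo-trig with respect to C7=C8; the five-membered alternatives (ketyl to C7, or enolate aldol at C7) are polarity-mismatched and trans-fused, and the side-chain 1,1-disubstituted alkene offers only 4-exo or 5-endo modes. C8 is set by the (E)-alkene geometry, because in the half-chair fused trans to the ring A chair the methyl stays anti to C6 and ends equatorial (8α). C9 is set by placing the C11 chain equatorial and the samarium-bound oxygen axial on the open α face, anti to the C10 methyl, which gives the 9α-alcohol. The step needs coupling to outrun plain 1,4-reduction of the enone, which is served by withholding any proton donor until the quench and by slow addition at −78 °C, and C5 is untouched because the enolate forms toward C7.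

Step 14
Reactants: 18 9α-hydroxy-6-ketone
Product: 19 15-[(tert-butyldimethylsilyl)oxy]labd-13(16)-ene-6β,9α-diol
Conditions: NaBH4, MeOH/THF, 0 °C
Reagents that add atoms: none
Why: Substrate-controlled carbonyl reduction in which hydride attacks C6 from the α face, the β face being screened by the syn-axial 4β- and 10β-methyl groups, to give the axial 6β-alcohol.

Step 15
Reactants: 19 6β,9α-diol
Product: 20 6β-acetoxy-15-[(tert-butyldimethylsilyl)oxy]labd-13(16)-en-9α-ol
Conditions: Ac2O, DMAP, pyridine, 40 °C
Reagents that add atoms: acetic anhydride, CC(=O)OC(C)=O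
Why: DMAP-catalysed acylation of the secondary 6β-hydroxyl, the tertiary 9α-hydroxyl being too hindered to react and the primary oxygen still silylated.

Step 16
Reactants: 20 6β-acetate silyl ether
Product: 21 6β-acetoxylabd-13(16)-ene-9α,15-diol
Conditions: HF·pyridine, THF/pyridine, 0 °C to rt
Reagents that add atoms: none
Why: Fluoride-driven cleavage of the primary silyl ether under buffered conditions that leave the acetate, the tertiary alcohol and the alkene intact.

Step 17
Reactants: 21 6β-acetoxylabd-13(16)-ene-9α,15-diol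
Product: 23 (13S)-6β-acetoxy-9α,13-epoxylabdane-15,16-diol, via epoxide 22 (not isolated)
Conditions: Hf(OtBu)4 (10 mol %), trans-cyclohexane-1,2-diamine-derived bishydroxamic acid ligand (11 mol %, antipode chosen for the 13R epoxide), cumene hydroperoxide (1.5 equiv), DMPU, 4 Å molecular sieves, toluene, 0 °C to rt; then CSA (10 mol %), CH2Cl2, 0 °C
Reagents that add atoms: cumene hydroperoxide, CC(C)(OO)c1ccccc1
Why: Hydroxyl-directed asymmetric epoxidation of the homoallylic alcohol on tetravalent hafnium (reagent control by the chiral ligand) should give the (13R)-13,16-epoxide, and acid-catalysed 5-exo-tet opening at the tertiary carbon by the 9α-hydroxyl with inversion closes ring C and sets C13 as S.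

Step 18
Reactants: 23 (13S)-6β-acetoxy-9α,13-epoxylabdane-15,16-diol
Product: 25 target, via lactol 24 (not isolated)
Conditions: TEMPO (0.2 equiv), PhI(OAc)2 (2.5 equiv), CH2Cl2, rt
Reagents that add atoms: none
Why: Oxidative lactonisation in which the oxoammonium salt takes the less hindered C15 primary alcohol (C16–OH is neopentylic and next to the ether oxygen) to the aldehyde, which closes to the lactol with C16–OH and is oxidised on to the γ-lactone, closing ring D without touching a stereocentre.

**Compound list**

1 | 3-methylbut-3-en-1-ol (isoprenol) | C=C(C)CCO | starting material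
2 | dilithio isoprenol (lithium 3-(lithiomethyl)but-3-en-1-olate) | [Li]CC(=C)CCO[Li] | intermediate
3 | 3-methylidenepentane-1,5-diol | C=C(CCO)CCO | intermediate
4 | 5-[(tert-butyldimethylsilyl)oxy]-3-methylidenepentan-1-ol | C=C(CCO)CCO[Si](C)(C)C(C)(C)C | intermediate
5 | tert-butyl[(5-iodo-3-methylidenepentyl)oxy]dimethylsilane | C=C(CCI)CCO[Si](C)(C)C(C)(C)C | intermediate
6 | (+)-sclareolide | C[C@@]12CC[C@H]3C(C)(C)CCC[C@]3(C)[C@H]1CC(=O)O2 | starting material
7 | 8α-hydroxy-11-homodriman-12-oic acid | C[C@@]1(O)CC[C@H]2C(C)(C)CCC[C@]2(C)[C@H]1CC(=O)O | intermediate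
8 | drim-9(11)-en-8α-ol | C=C1[C@](C)(O)CC[C@H]2C(C)(C)CCC[C@]12C | intermediate
9 | 8α-hydroxy-11-nordriman-9-one | O=C1[C@](C)(O)CC[C@H]2C(C)(C)CCC[C@]12C | intermediate
10 | (1S,2S)-1,3,3-trimethyl-2-(3-oxobutyl)cyclohexane-1-carboxylic acid | CC(=O)CC[C@H]1C(C)(C)CCC[C@]1(C)C(=O)O | intermediate
11 | (1S,2S)-1,3,3-trimethyl-2-[(1E)-3-oxobut-1-en-1-yl]cyclohexane-1-carboxylic acid | CC(=O)/C=C/[C@H]1C(C)(C)CCC[C@]1(C)C(=O)O | intermediate
12 | (1S,2S)-2-(3-acetyloxiran-2-yl)-1,3,3-trimethylcyclohexane-1-carboxylic acid (trans-epoxide, both diastereomers) | CC(=O)C1OC1[C@H]2C(C)(C)CCC[C@]2(C)C(=O)O | intermediate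
13 | (1S,2S)-2-[(2E)-1-hydroxybut-2-en-1-yl]-1,3,3-trimethylcyclohexane-1-carboxylic acid (C6 epimers) | C/C=C/C(O)[C@H]1C(C)(C)CCC[C@]1(C)C(=O)O | intermediate
14 | (3aS,7aS)-4,4,7a-trimethyl-3-[(1E)-prop-1-en-1-yl]hexahydro-2-benzofuran-1(3H)-one (trans-fused, C6 epimers) | C/C=C/C1OC(=O)[C@@]2(C)CCCC(C)(C)[C@H]12 | intermediate
15 | {5-[(tert-butyldimethylsilyl)oxy]-3-methylidenepentyl}lithium | [Li]CCC(=C)CCO[Si](C)(C)C(C)(C)C | intermediate
16 | 1-[(1S,2S)-2-[(2E)-1-hydroxybut-2-en-1-yl]-1,3,3-trimethylcyclohexyl]-6-[(tert-butyldimethylsilyl)oxy]-4-methylidenehexan-1-one (C6 epimers) | C/C=C/C(O)[C@H]1C(C)(C)CCC[C@]1(C)C(=O)CCC(=C)CCO[Si](C)(C)C(C)(C)C | intermediate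
17 | (2E)-1-[(1S,2S)-2-{6-[(tert-butyldimethylsilyl)oxy]-4-methylidenehexanoyl}-2,6,6-trimethylcyclohexyl]but-2-en-1-one | C/C=C/C(=O)[C@H]1C(C)(C)CCC[C@]1(C)C(=O)CCC(=C)CCO[Si](C)(C)C(C)(C)C | intermediate
18 | 15-[(tert-butyldimethylsilyl)oxy]-9α-hydroxylabd-13(16)-en-6-one (8α-methyl) | O=C1C[C@@H](C)[C@](O)(CCC(=C)CCO[Si](C)(C)C(C)(C)C)[C@@]2(C)CCCC(C)(C)[C@H]12 | intermediate
19 | 15-[(tert-butyldimethylsilyl)oxy]labd-13(16)-ene-6β,9α-diol | O[C@@H]1C[C@@H](C)[C@](O)(CCC(=C)CCO[Si](C)(C)C(C)(C)C)[C@@]2(C)CCCC(C)(C)[C@H]12 | intermediate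
20 | 6β-acetoxy-15-[(tert-butyldimethylsilyl)oxy]labd-13(16)-en-9α-ol | CC(=O)O[C@@H]1C[C@@H](C)[C@](O)(CCC(=C)CCO[Si](C)(C)C(C)(C)C)[C@@]2(C)CCCC(C)(C)[C@H]12 | intermediate
21 | 6β-acetoxylabd-13(16)-ene-9α,15-diol | CC(=O)O[C@@H]1C[C@@H](C)[C@](O)(CCC(=C)CCO)[C@@]2(C)CCCC(C)(C)[C@H]12 | intermediate
22 | (13R)-6β-acetoxy-13,16-epoxylabdane-9α,15-diol | CC(=O)O[C@@H]1C[C@@H](C)[C@](O)(CC[C@@]3(CCO)CO3)[C@@]2(C)CCCC(C)(C)[C@H]12 | intermediate
23 | (13S)-6β-acetoxy-9α,13-epoxylabdane-15,16-diol | CC(=O)O[C@@H]1C[C@@H](C)[C@]2(CC[C@@](CO)(CCO)O2)[C@@]2(C)CCCC(C)(C)[C@H]12 | intermediate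
24 | (13S)-6β-acetoxy-9α,13:15,16-diepoxylabdan-15-ol (lactol, both anomers) | CC(=O)O[C@@H]1C[C@@H](C)[C@]2(CC[C@]3(COC(O)C3)O2)[C@@]2(C)CCCC(C)(C)[C@H]12 | intermediate
25 | (13S)-6β-acetoxy-9α,13-epoxylabdan-15,16-olide | CC(=O)O[C@@H]1C[C@@H](C)[C@]2(CC[C@]3(COC(=O)C3)O2)[C@@]2(C)CCCC(C)(C)[C@H]12 | target

**Step count**

Total: 18 steps. Longest linear sequence: 15 steps (steps 4 to 18, from (+)-sclareolide 6 to 25); the iodide branch is steps 1 to 3.

**Steps most likely to fail**

Step 13. The enone may be reduced at C7=C8 before ring closure, or the ring may close with the C11 chain axial and give the wrong C9 configuration. Fallback: the same bond is made by a neutral tin hydride radical chain, which forms no enolate and uses no excess reductant. It sets out from 17, with Bu3SnH (syringe-pump addition) and AIBN in benzene at 80 °C. The O-stannyl ketyl radical, formed reversibly at either carbonyl, joins C9 to C8, and hydrogen transfer from the stannane carries the chain to the 9-O-tributylstannyl ether of 18, F1. Aqueous KF work-up removes the tin and the route is rejoined at 18.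

Step 17. The epoxidation may show poor facial selectivity on the 1,1-disubstituted alkene, or the ring opening may go through a carbocation and erode the inversion; either gives a C13 mixture. Fallback: C13 is set by separation and equilibration instead of by the catalyst. It sets out from 21 with mCPBA and NaHCO3 in CH2Cl2, then CSA. This gives epoxide 22 together with its (13S)-epimer F2, and from them diol 23 together with its (13R)-epimer F3. The mixture is taken through the conditions of step 18 to 25 and its 13-epimer F4, which are separated by chromatography. F4 is treated with DBU in MeCN, which opens ring C by β-elimination of the C9 alkoxide to the 9α-hydroxy butenolide F5 and recloses it by oxa-Michael addition to both C13 epimers; the mixture is separated again. The route is rejoined at 25.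

Step 10. The epoxy ketone hydrazone may cyclise to a hydroxy-pyrazoline instead of losing N2, so that little allylic alcohol forms. Fallback: the three-carbon enone unit is removed and rebuilt. It sets out from 11 with O3 in CH2Cl2/MeOH at −78 °C and Me2S, which gives (1S,2S)-2-formyl-1,3,3-trimethylcyclohexane-1-carboxylic acid F6. Prop-1-enylmagnesium bromide (2.2 equiv, E-enriched) in THF at −78 °C then gives hydroxy acid 13, and EDC·HCl with DMAP closes the lactone. The route is rejoined at 14; any Z-enone present later at 17 would be equilibrated to E with catalytic iodine.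

**Further compounds**

F1 | step 13 | 9-O-tributylstannyl ether of 18 | O=C1C[C@@H](C)[C@](O[Sn](CCCC)(CCCC)CCCC)(CCC(=C)CCO[Si](C)(C)C(C)(C)C)[C@@]2(C)CCCC(C)(C)[C@H]12
F2 | step 17 | (13S)-6β-acetoxy-13,16-epoxylabdane-9α,15-diol | CC(=O)O[C@@H]1C[C@@H](C)[C@](O)(CC[C@]3(CCO)CO3)[C@@]2(C)CCCC(C)(C)[C@H]12
F3 | step 17 | (13R)-6β-acetoxy-9α,13-epoxylabdane-15,16-diol | CC(=O)O[C@@H]1C[C@@H](C)[C@]2(CC[C@](CO)(CCO)O2)[C@@]2(C)CCCC(C)(C)[C@H]12
F4 | step 17 | 13-epimer of the target | CC(=O)O[C@@H]1C[C@@H](C)[C@]2(CC[C@@]3(COC(=O)C3)O2)[C@@]2(C)CCCC(C)(C)[C@H]12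
F5 | step 17 | 6β-acetoxy-9α-hydroxylabd-13-en-15,16-olide | CC(=O)O[C@@H]1C[C@@H](C)[C@](O)(CCC3=CC(=O)OC3)[C@@]2(C)CCCC(C)(C)[C@H]12
F6 | step 10 | (1S,2S)-2-formyl-1,3,3-trimethylcyclohexane-1-carboxylic acid | O=C[C@H]1C(C)(C)CCC[C@]1(C)C(=O)O
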